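**Retrosynthetic overview**

- The target is a 2,5-diaryl-3,4-dimethyltetrahydrofuran (O1, C2–C5; C2/C3 cis, C3/C4 trans, C4/C5 trans). It carries two identical erythro (1R,2S) 1-aryl-1-hydroxypropan-2-yl aryl ethers. These are cut first: double SN2 of a core bisphenol on an (R)-lactate-derived α-tosyloxy ketone (inversion), then chelation-controlled ketone reduction.
- The plan rests on C5 of the tetrahydrofuran ring. It is a benzylic ether carbon para to an aryl oxygen, and its aryl group is trans to the C4 methyl. O1–C5 is therefore the bond a hydroxyl group makes when it adds to the para-quinone methide of a 4-alkylguaiacol.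
- The tetrahydrofuran is the only ring formed. It is closed at O1–C5 by oxidising an open-chain guaiacol. The aryl ring on C2 carries Br in place of its oxygen, which keeps the cis C2/C3 carbinol inert. Br is turned into OH afterwards by borylation and oxidation.
- In the open chain, C2/C3 come from an Evans syn aldol and C4–C5 from a benzylic Grignard reagent on the Weinreb amide. C4 comes from hydroxyl-directed hydrogenation of the 1,1-disubstituted (C4=CH2) alkene.

Key step: step 11

Remark: the labels O1, C2, C3, C4, C5 count the tetrahydrofuran ring from oxygen through the carbon that bears the bromoaryl (later aryloxyaryl) group. The same labels are used for the open-chain carbons, while systematic names number independently. The target SMILES is read as (2R,3R,4R,5S) in the core and (1R,2S), erythro, in both side chains.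

**Route**

Step 1
Reactants: 1 vanillin
Product: 2 3-methoxy-4-(triisopropylsilyloxy)benzaldehyde
Conditions: TIPSCl, imidazole, DMF, rt
Reagents that add atoms: triisopropylsilyl chloride, CC(C)[Si](Cl)(C(C)C)C(C)C
Why: Phenol silylation gives a bulky aryl silyl ether that should survive the later Grignard and titanium reagents and leave with fluoride.

Step 2
Reactants: 2 3-methoxy-4-(triisopropylsilyloxy)benzaldehyde
Product: 3 [3-methoxy-4-(triisopropylsilyloxy)phenyl]methanol
Conditions: NaBH4, MeOH, 0 °C
Reagents that add atoms: none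
Why: Borohydride reduction of the aldehyde leaves the aryl silyl ether intact and creates no stereocentre.

Step 3
Reactants: 3 [3-methoxy-4-(triisopropylsilyloxy)phenyl]methanol
Product: 4 [4-(chloromethyl)-2-methoxyphenoxy]triisopropylsilane
Conditions: SOCl2, CH2Cl2, 0 °C; volatiles removed in vacuo, used at once
Reagents that add atoms: thionyl chloride, O=S(Cl)Cl
Why: Chlorodehydroxylation of an electron-rich benzylic alcohol is fast at low temperature, and the chloride is preferred over the bromide because it restrains Wurtz coupling during Grignard formation.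

Step 4
Reactants: 5 (S)-4-benzyl-3-propionyloxazolidin-2-one; 6 4-bromo-3-methoxybenzaldehyde
Product: 8 (S)-4-benzyl-3-[(2S,3S)-3-(4-bromo-3-methoxyphenyl)-3-hydroxy-2-methylpropanoyl]oxazolidin-2-one, via dibutylboron (Z)-enolate 7 (not isolated)
Conditions: Bu2BOTf, Et3N, CH2Cl2, 0 °C; 6, −78 → 0 °C; pH 7 buffer, MeOH, 30 % H2O2, 0 °C
Reagents that add atoms: none
Why: In this Evans syn aldol reaction the Z-boron enolate reacts through a closed chair transition state on the face away from the auxiliary benzyl group, which sets C2 (S) and C3 in the syn relation that becomes the cis C2/C3 relation of the ring.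

Step 5
Reactants: 8 aldol adduct
Product: 9 (2S,3S)-3-(4-bromo-3-methoxyphenyl)-3-hydroxy-N-methoxy-N,2-dimethylpropanamide
Conditions: MeONHMe·HCl, AlMe3, THF/CH2Cl2, −10 °C → rt; aq potassium sodium tartrate
Reagents that add atoms: N,O-dimethylhydroxylamine hydrochloride, CNOC.Cl
Why: Weinreb transamidation with the aluminium amide attacks the exocyclic imide carbonyl, is assisted by the free β-hydroxyl, and leaves both stereocentres untouched.

Step 6
Reactants: 9 β-hydroxy Weinreb amide
Product: 10 (2S,3S)-3-(4-bromo-3-methoxyphenyl)-3-(tert-butyldimethylsilyloxy)-N-methoxy-N,2-dimethylpropanamide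
Conditions: TBSOTf, 2,6-lutidine, CH2Cl2, 0 °C
Reagents that add atoms: tert-butyldimethylsilyl triflate, CC(C)(C)[Si](C)(C)OS(=O)(=O)C(F)(F)F
Why: Silylation of the carbinol removes the retro-aldol pathway of a magnesium aldolate and the acidic proton before the organometallic steps.

Step 7
Reactants: 4 benzylic chloride; 10 silylated Weinreb amide
Product: 12 (3S,4S)-4-(4-bromo-3-methoxyphenyl)-4-(tert-butyldimethylsilyloxy)-1-[3-methoxy-4-(triisopropylsilyloxy)phenyl]-3-methylbutan-2-one, via benzylic Grignard reagent 11 (not isolated)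
Conditions: 4, Mg turnings (activated with 1,2-dibromoethane), THF, 0 °C, slow addition; then 10, THF, 0 °C → rt; aq NH4Cl
Reagents that add atoms: none
Why: In the Weinreb ketone synthesis the magnesium-chelated tetrahedral adduct stops the addition at the ketone stage and forms C4–C5, while the aryl C–Br bond is inert to a benzylic Grignard reagent at this temperature.

Step 8
Reactants: 12 benzyl ketone
Product: 13 {4-[(3R,4S)-4-(4-bromo-3-methoxyphenyl)-4-(tert-butyldimethylsilyloxy)-3-methyl-2-methylidenebutyl]-2-methoxyphenoxy}triisopropylsilane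
Conditions: Cp2TiMe2, toluene, 70 °C, dark
Reagents that add atoms: dimethyltitanocene Cp2TiMe2, [CH3-].[CH3-].[Ti+4].c1cc[cH-]c1.c1cc[cH-]c1
Why: In the Petasis methylenation the thermally formed Cp2Ti=CH2 is not basic, so the readily enolised benzyl ketone should be methylenated without C3 epimerisation, β-elimination of the silyloxy group or drift of the new alkene into conjugation.

Step 9
Reactants: 13 bis-silyl ether
Product: 14 4-[(3R,4S)-4-(4-bromo-3-methoxyphenyl)-4-hydroxy-3-methyl-2-methylidenebutyl]-2-methoxyphenol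
Conditions: TBAF, AcOH (1:1), THF, rt
Reagents that add atoms: none
Why: Buffered fluoride cleaves both silyl ethers in one operation, which frees the directing C2 hydroxyl and the phenol needed for the key step without exposing the allylbenzene unit to strong base.

Step 10
Reactants: 14 homoallylic alcohol
Product: 15 4-[(2S,3R,4S)-4-(4-bromo-3-methoxyphenyl)-4-hydroxy-2,3-dimethylbutyl]-2-methoxyphenol
Conditions: [Ir(cod)(PCy3)(py)]PF6 (5 mol %), H2 (20 bar), CH2Cl2, 0 °C → rt
Reagents that add atoms: none
Why: In this hydroxyl-directed hydrogenation the C2 hydroxyl binds the cationic iridium in a chelate where the C3 methyl lies toward the =CH2 terminus (only a methyl/hydrogen allylic 1,3-contact), the C3 hydrogen faces the CH2Ar branch (least allylic 1,2-strain) and the C2 aryl group is pseudo-equatorial, so hydrogen should reach C4 to place the new methyl syn to the C3 methyl along the chain, whereas the conjugated trisubstituted isomer would present the opposite prochirality in the same chelate, which is why the alkene sits in the 1,1-disubstituted position and pressure is used to outrun its migration.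

Step 11
Reactants: 15 open-chain hydroxy guaiacol
Product: 17 4-[(2R,3R,4R,5S)-5-(4-bromo-3-methoxyphenyl)-3,4-dimethyloxolan-2-yl]-2-methoxyphenol, via para-quinone methide 16 (not isolated)
Conditions: Ag2O (1.1 equiv, freshly prepared), CH2Cl2 (0.005 M), 4 Å molecular sieves, rt, dark; filtration through Celite
Reagents that add atoms: none
Why: Ag2O takes two electrons and two protons (the phenolic O–H and one C5–H) from the guaiacol ring of 15 to give para-quinone methide 16, and the C2 hydroxyl then adds to the methide carbon C5 in an oxa-1,6-addition that restores the aromatic ring and forms O1–C5. The closest known reaction types are the Ag2O oxidation of 4-alkyl-2-methoxyphenols to their quinone methides and the capture of such methides by an internal hydroxyl when dibenzylbutane lignans are oxidised to epoxylignans. The tetrahydrofuran closes in the 5-exo-trig mode, because the C5=C(aryl) bond lies outside the forming ring. The new C5 stereocentre is controlled by allylic 1,3-strain in 16: the C4–H bond eclipses the methide plane opposite the ortho C–H, the C4 methyl and C3 then lie on opposite faces, and the tethered oxygen can reach C5 only from the C3 face, which should put the C5 aryl group trans to the C4 methyl and cis to the C2 aryl group, and since this is also the more stable epimer any reversible reopening through 16 should converge on it. The step needs oxidation of one ring only, which is secured because only one ring is a free phenol and the bromo-substituted ring cannot form a methide, so C2–H, the C2–O bond and the cis C2/C3 relation are untouched. The neutral medium disfavours Friedel–Crafts closure to an aryltetralin, high dilution disfavours phenoxyl coupling, and the small excess of oxidant limits a second oxidation at C5.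

Step 12
Reactants: 17 bromo phenol
Product: 18 2-methoxy-4-{(2R,3R,4R,5S)-5-[3-methoxy-4-(4,4,5,5-tetramethyl-1,3,2-dioxaborolan-2-yl)phenyl]-3,4-dimethyloxolan-2-yl}phenol
Conditions: B2pin2, Pd(dppf)Cl2 (5 mol %), KOAc, 1,4-dioxane, 90 °C
Reagents that add atoms: bis(pinacolato)diboron, CC1(C)OB(OC1(C)C)B1OC(C)(C)C(C)(C)O1
Why: The Miyaura borylation (oxidative addition of zerovalent palladium into C–Br, acetate-assisted transmetalation, reductive elimination) uses only the weak base KOAc, which the free phenol and both benzylic ether bonds should tolerate.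

Step 13
Reactants: 18 aryl boronate
Product: 19 4,4'-[(2R,3R,4R,5S)-3,4-dimethyloxolane-2,5-diyl]bis(2-methoxyphenol)
Conditions: 30 % H2O2, aq NaOH, THF, 0 °C; Na2S2O3, then NH4Cl to pH 7
Reagents that add atoms: hydrogen peroxide, OO
Why: In this ipso-hydroxylation hydroperoxide adds to boron and the aryl group migrates from boron to oxygen at the same ring position, and the cold, non-acidic work-up protects the C2 benzylic ether, which is acid-labile from here on.

Step 14
Reactants: 20 methyl (R)-lactate
Product: 21 (R)-2-hydroxy-N-methoxy-N-methylpropanamide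
Conditions: MeONHMe·HCl, iPrMgCl, THF, −20 → 0 °C; aq NH4Cl
Reagents that add atoms: N,O-dimethylhydroxylamine hydrochloride, CNOC.Cl
Why: Ester aminolysis by the magnesium amide gives the Weinreb amide at low temperature, and the magnesium alkoxide of the free hydroxyl shields the stereocentre from enolisation.

Step 15
Reactants: 21 lactic Weinreb amide; 22 4-bromo-1,2-dimethoxybenzene
Product: 24 (R)-1-(3,4-dimethoxyphenyl)-2-hydroxypropan-1-one, via arylmagnesium bromide 23 (not isolated)
Conditions: 22, Mg, THF, reflux; then 21 (0.4 equiv), 0 °C → rt; aq NH4Cl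
Reagents that add atoms: none
Why: In this Weinreb ketone synthesis the first equivalent of Grignard reagent deprotonates the hydroxyl, the second adds, and the ketone is released only on quench, so the α-stereocentre should not racemise.

Step 16
Reactants: 24 α-hydroxy ketone
Product: 25 (R)-1-(3,4-dimethoxyphenyl)-1-oxopropan-2-yl 4-methylbenzenesulfonate
Conditions: TsCl, Et3N, DMAP (cat.), CH2Cl2, 0 °C
Reagents that add atoms: 4-toluenesulfonyl chloride, Cc1ccc(S(=O)(=O)Cl)cc1
Why: O-sulfonylation breaks no bond at the stereocentre, so the R configuration is retained in an electrophile activated for SN2 by the neighbouring carbonyl.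

Step 17
Reactants: 19 bisphenol; 25 α-tosyloxy ketone (2.3 equiv)
Product: 26 (2S,2'S)-2,2'-{[(2R,3R,4R,5S)-3,4-dimethyloxolane-2,5-diyl]bis[(2-methoxy-4,1-phenylene)oxy]}bis[1-(3,4-dimethoxyphenyl)propan-1-one]
Conditions: BEMP (2-tert-butylimino-2-diethylamino-1,3-dimethylperhydro-1,3,2-diazaphosphorine, 2.3 equiv), CH2Cl2, rt
Reagents that add atoms: none
Why: In this double Williamson-type SN2 etherification the naked phenoxides formed by the non-nucleophilic phosphazene base displace the α-keto tosylate with inversion (R to S at each C–O carbon) at a rate that should outrun enolisation of the electrophile or product.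

Step 18
Reactants: 26 bis(α-aryloxy ketone)
Product: 27 (1R,2S)-1-(3,4-dimethoxyphenyl)-2-{4-[(2R,3R,4R,5S)-5-{4-[(1R,2S)-1-(3,4-dimethoxyphenyl)-1-hydroxypropan-2-yl]oxy-3-methoxyphenyl}-3,4-dimethyloxolan-2-yl]-2-methoxyphenoxy}propan-1-ol (target)
Conditions: Zn(BH4)2 (ethereal solution), CH2Cl2/Et2O, −78 → −30 °C; aq NH4Cl
Reagents that add atoms: none
Why: In this chelation-controlled (Cram chelate) reduction zinc bridges the carbonyl oxygen and the α-aryloxy oxygen, with support from the ortho methoxy group, and hydride enters from the face of the α-hydrogen opposite the α-methyl, which should set each carbinol as R, erythro to the S ether carbon.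

**Compound list**

1 | vanillin | O=Cc1ccc(O)c(OC)c1 | starting material
2 | 3-methoxy-4-(triisopropylsilyloxy)benzaldehyde | O=Cc1ccc(O[Si](C(C)C)(C(C)C)C(C)C)c(OC)c1 | intermediate
3 | [3-methoxy-4-(triisopropylsilyloxy)phenyl]methanol | OCc1ccc(O[Si](C(C)C)(C(C)C)C(C)C)c(OC)c1 | intermediate
4 | [4-(chloromethyl)-2-methoxyphenoxy]triisopropylsilane | ClCc1ccc(O[Si](C(C)C)(C(C)C)C(C)C)c(OC)c1 | intermediate
5 | (S)-4-benzyl-3-propionyloxazolidin-2-one | CCC(=O)N1[C@@H](Cc2ccccc2)COC1=O | starting material
6 | 4-bromo-3-methoxybenzaldehyde | O=Cc1ccc(Br)c(OC)c1 | starting material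
7 | dibutylboron (Z)-enolate of 5 | C/C=C(\OB(CCCC)CCCC)N1[C@@H](Cc2ccccc2)COC1=O | intermediate
8 | (S)-4-benzyl-3-[(2S,3S)-3-(4-bromo-3-methoxyphenyl)-3-hydroxy-2-methylpropanoyl]oxazolidin-2-one | COc1cc([C@@H](O)[C@H](C)C(=O)N2[C@@H](Cc3ccccc3)COC2=O)ccc1Br | intermediate
9 | (2S,3S)-3-(4-bromo-3-methoxyphenyl)-3-hydroxy-N-methoxy-N,2-dimethylpropanamide | COc1cc([C@@H](O)[C@H](C)C(=O)N(C)OC)ccc1Br | intermediate
10 | (2S,3S)-3-(4-bromo-3-methoxyphenyl)-3-(tert-butyldimethylsilyloxy)-N-methoxy-N,2-dimethylpropanamide | COc1cc([C@@H](O[Si](C)(C)C(C)(C)C)[C@H](C)C(=O)N(C)OC)ccc1Br | intermediate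
11 | [3-methoxy-4-(triisopropylsilyloxy)benzyl]magnesium chloride | Cl[Mg]Cc1ccc(O[Si](C(C)C)(C(C)C)C(C)C)c(OC)c1 | intermediate
12 | (3S,4S)-4-(4-bromo-3-methoxyphenyl)-4-(tert-butyldimethylsilyloxy)-1-[3-methoxy-4-(triisopropylsilyloxy)phenyl]-3-methylbutan-2-one | COc1cc([C@@H](O[Si](C)(C)C(C)(C)C)[C@H](C)C(=O)Cc2ccc(O[Si](C(C)C)(C(C)C)C(C)C)c(OC)c2)ccc1Br | intermediate
13 | {4-[(3R,4S)-4-(4-bromo-3-methoxyphenyl)-4-(tert-butyldimethylsilyloxy)-3-methyl-2-methylidenebutyl]-2-methoxyphenoxy}triisopropylsilane | COc1cc([C@@H](O[Si](C)(C)C(C)(C)C)[C@H](C)C(=C)Cc2ccc(O[Si](C(C)C)(C(C)C)C(C)C)c(OC)c2)ccc1Br | intermediate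
14 | 4-[(3R,4S)-4-(4-bromo-3-methoxyphenyl)-4-hydroxy-3-methyl-2-methylidenebutyl]-2-methoxyphenol | COc1cc([C@@H](O)[C@H](C)C(=C)Cc2ccc(O)c(OC)c2)ccc1Br | intermediate
15 | 4-[(2S,3R,4S)-4-(4-bromo-3-methoxyphenyl)-4-hydroxy-2,3-dimethylbutyl]-2-methoxyphenol | COc1cc([C@@H](O)[C@H](C)[C@@H](C)Cc2ccc(O)c(OC)c2)ccc1Br | intermediate
16 | 4-[(2S,3R,4S)-4-(4-bromo-3-methoxyphenyl)-4-hydroxy-2,3-dimethylbutylidene]-2-methoxycyclohexa-2,5-dien-1-one | COc1cc([C@@H](O)[C@H](C)[C@@H](C)C=C2C=CC(=O)C(OC)=C2)ccc1Br | intermediate
17 | 4-[(2R,3R,4R,5S)-5-(4-bromo-3-methoxyphenyl)-3,4-dimethyloxolan-2-yl]-2-methoxyphenol | COc1cc([C@H]2O[C@@H](c3ccc(O)c(OC)c3)[C@H](C)[C@H]2C)ccc1Br | intermediate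
18 | 2-methoxy-4-{(2R,3R,4R,5S)-5-[3-methoxy-4-(4,4,5,5-tetramethyl-1,3,2-dioxaborolan-2-yl)phenyl]-3,4-dimethyloxolan-2-yl}phenol | COc1cc([C@H]2O[C@@H](c3ccc(O)c(OC)c3)[C@H](C)[C@H]2C)ccc1B4OC(C)(C)C(C)(C)O4 | intermediate
19 | 4,4'-[(2R,3R,4R,5S)-3,4-dimethyloxolane-2,5-diyl]bis(2-methoxyphenol) | COc1cc([C@H]2O[C@@H](c3ccc(O)c(OC)c3)[C@H](C)[C@H]2C)ccc1O | intermediate
20 | methyl (R)-lactate | C[C@@H](O)C(=O)OC | starting material
21 | (R)-2-hydroxy-N-methoxy-N-methylpropanamide | C[C@@H](O)C(=O)N(C)OC | intermediate
22 | 4-bromo-1,2-dimethoxybenzene | COc1ccc(Br)cc1OC | starting material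
23 | 3,4-dimethoxyphenylmagnesium bromide | COc1ccc([Mg]Br)cc1OC | intermediate
24 | (R)-1-(3,4-dimethoxyphenyl)-2-hydroxypropan-1-one | C[C@@H](O)C(=O)c1ccc(OC)c(OC)c1 | intermediate
25 | (R)-1-(3,4-dimethoxyphenyl)-1-oxopropan-2-yl 4-methylbenzenesulfonate | C[C@@H](OS(=O)(=O)c1ccc(C)cc1)C(=O)c1ccc(OC)c(OC)c1 | intermediate
26 | (2S,2'S)-2,2'-{[(2R,3R,4R,5S)-3,4-dimethyloxolane-2,5-diyl]bis[(2-methoxy-4,1-phenylene)oxy]}bis[1-(3,4-dimethoxyphenyl)propan-1-one] | COc1ccc(C(=O)[C@H](C)Oc2ccc([C@H]3O[C@@H](c4ccc(O[C@@H](C)C(=O)c5ccc(OC)c(OC)c5)c(OC)c4)[C@H](C)[C@H]3C)cc2OC)cc1OC | intermediate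
27 | (1R,2S)-1-(3,4-dimethoxyphenyl)-2-{4-[(2R,3R,4R,5S)-5-{4-[(1R,2S)-1-(3,4-dimethoxyphenyl)-1-hydroxypropan-2-yl]oxy-3-methoxyphenyl}-3,4-dimethyloxolan-2-yl]-2-methoxyphenoxy}propan-1-ol | COc1ccc([C@@H](O)[C@H](C)Oc2ccc([C@H]3O[C@@H](c4ccc(O[C@@H](C)[C@H](O)c5ccc(OC)c(OC)c5)c(OC)c4)[C@H](C)[C@H]3C)cc2OC)cc1OC | target

**Step count**

Total step count: 18.
Longest linear sequence: 12 steps. This is steps 4–13, 17 and 18 from 5 and 6. The count is the same from 1 through steps 1–3, 7–13, 17 and 18.

**Steps most likely to fail**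

**Step 11 (key step).**
- Risk: the phenoxyl radical may couple at its free ortho position. The methide may tautomerise to the styrene before the hydroxyl arrives. The product may also be oxidised a second time at C5.
- Fallback: it sets out from 15 and returns at 17, and it separates oxidation from ring closure.
- DDQ (1 equiv) in MeOH at 0 °C removes hydride from C5 in a two-electron process, and the solvent traps the methide. This should give 4-[(2R,3R,4S)-4-(4-bromo-3-methoxyphenyl)-4-hydroxy-1-methoxy-2,3-dimethylbutyl]-2-methoxyphenol F1 as a mixture of epimers at the methoxy carbon.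
- Catalytic pyridinium 4-toluenesulfonate in CH2Cl2 then ionises only the para-hydroxybenzylic methyl ether. The C2 hydroxyl captures the cation reversibly, so the ring should close under thermodynamic control to the C4/C5-trans isomer 17. The bromoaryl carbinol does not ionise under these conditions.

**Step 10.**
- Risk: facial selectivity is lost if reduction proceeds outside the hydroxyl chelate. A metal hydride may also move the alkene into conjugation before it is reduced.
- Fallback: it sets out from 13 and returns at 15. It replaces substrate direction by catalyst control on a different alkene class, with the hydroxyl masked.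
- RuHCl(CO)(PPh3)3 (cat.) in toluene at 80 °C deliberately isomerises 13. The product should be the conjugated {4-[(1E,3R,4S)-4-(4-bromo-3-methoxyphenyl)-4-(tert-butyldimethylsilyloxy)-2,3-dimethylbut-1-en-1-yl]-2-methoxyphenoxy}triisopropylsilane F2.
- Asymmetric hydrogenation of this unfunctionalised trisubstituted aryl alkene follows, using [Ir(cod)(tBu-PHOX)]BArF under H2 (50 bar) in CH2Cl2. The matching ligand antipode is chosen by testing both. This should give {4-[(2S,3R,4S)-4-(4-bromo-3-methoxyphenyl)-4-(tert-butyldimethylsilyloxy)-2,3-dimethylbutyl]-2-methoxyphenoxy}triisopropylsilane F3.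
- TBAF/AcOH in THF then releases 15.

**Step 18.**
- Risk: chelation is incomplete because an aryl ether oxygen is a weak donor, so open-chain attack competes and erythro selectivity erodes at two independent sites.
- Fallback: it sets out from 26 and returns at 27. It uses the non-chelated pathway on purpose and then inverts the carbinols.
- Bu4NBH4 in CH2Cl2/MeOH at −78 °C has no chelating cation and follows polar Felkin–Anh control. It should give the bis-threo diol (1S,2S)-1-(3,4-dimethoxyphenyl)-2-{4-[(2R,3R,4R,5S)-5-{4-[(1S,2S)-1-(3,4-dimethoxyphenyl)-1-hydroxypropan-2-yl]oxy-3-methoxyphenyl}-3,4-dimethyloxolan-2-yl]-2-methoxyphenoxy}propan-1-ol F4.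
- A double Mitsunobu reaction (4-nitrobenzoic acid, PPh3, DIAD, toluene, 0 °C) inverts both carbinols to the bis(4-nitrobenzoate) of 27 F5.
- K2CO3 in MeOH at 0 °C then removes the esters to give 27.

**Further compounds**

F1 | step 11 | 4-[(2R,3R,4S)-4-(4-bromo-3-methoxyphenyl)-4-hydroxy-1-methoxy-2,3-dimethylbutyl]-2-methoxyphenol (epimers at C1) | COc1cc([C@@H](O)[C@H](C)[C@@H](C)C(OC)c2ccc(O)c(OC)c2)ccc1Br
F2 | step 10 | {4-[(1E,3R,4S)-4-(4-bromo-3-methoxyphenyl)-4-(tert-butyldimethylsilyloxy)-2,3-dimethylbut-1-en-1-yl]-2-methoxyphenoxy}triisopropylsilane | COc1cc([C@@H](O[Si](C)(C)C(C)(C)C)[C@H](C)/C(C)=C/c2ccc(O[Si](C(C)C)(C(C)C)C(C)C)c(OC)c2)ccc1Br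
F3 | step 10 | {4-[(2S,3R,4S)-4-(4-bromo-3-methoxyphenyl)-4-(tert-butyldimethylsilyloxy)-2,3-dimethylbutyl]-2-methoxyphenoxy}triisopropylsilane | COc1cc([C@@H](O[Si](C)(C)C(C)(C)C)[C@H](C)[C@@H](C)Cc2ccc(O[Si](C(C)C)(C(C)C)C(C)C)c(OC)c2)ccc1Br
F4 | step 18 | bis-threo (1S,2S;1S,2S) diastereomer of 27 | COc1ccc([C@H](O)[C@H](C)Oc2ccc([C@H]3O[C@@H](c4ccc(O[C@@H](C)[C@@H](O)c5ccc(OC)c(OC)c5)c(OC)c4)[C@H](C)[C@H]3C)cc2OC)cc1OC
F5 | step 18 | bis(4-nitrobenzoate) of 27, (1R,2S) in both side chains | COc1ccc([C@@H](OC(=O)c6ccc(cc6)[N+](=O)[O-])[C@H](C)Oc2ccc([C@H]3O[C@@H](c4ccc(O[C@@H](C)[C@H](OC(=O)c7ccc(cc7)[N+](=O)[O-])c5ccc(OC)c(OC)c5)c(OC)c4)[C@H](C)[C@H]3C)cc2OC)cc1OC
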